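**Retrosynthetic overview**
1. Target 18 ⇐ aryl bromide 17 by a final Suzuki coupling; the propenyl group is introduced only after the ozonolysis and acid steps.
2. The dihydrofuran ring (the only ring made; both benzene rings are bought) ⇐ acid-triggered closure of phenol/benzylic alcohol 15 through the para-oxybenzyl cation, with C2 set trans to C3.
3. 15 ⇐ lactol 10 + syringyl Grignard reagent 13; 10 ⇐ ozonolysis of the ortho-(pent-3-en-2-yl)phenol 7.
4. 7 ⇐ aromatic Claisen [3,3] rearrangement of the aryl (R,Z)-pent-3-en-2-yl ether 5, which forms the C3–C3a bond and sets C3 by 1,3-chirality transfer.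
5. 5 ⇐ ethyl (S)-lactate 2 + 4-bromo-2-methoxyphenol 1 (Mitsunobu inversion, then half-reduction/Z-Wittig).

Assumption: the SMILES is read as the (2S,3S)-trans isomer; compounds 1, 2, 11, ethyl (R)-lactate and (E)-prop-1-enylboronic acid are taken as commercial.

**Step 1**
Reactants: 1 4-bromo-2-methoxyphenol; 2 ethyl (S)-lactate
Product: 3 ethyl (2R)-2-(4-bromo-2-methoxyphenoxy)propanoate
Conditions: PPh3, DIAD, THF, 0 °C → rt
Reagents that add atoms: none
Why: Mitsunobu etherification, in which the phenol displaces the activated oxyphosphonium of the α-hydroxy ester by SN2 with clean inversion, turning the bought (S) centre into (R).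

**Step 2**
Reactants: 3 ethyl (2R)-2-(4-bromo-2-methoxyphenoxy)propanoate
Product: 5 4-bromo-2-methoxy-1-{[(2R,3Z)-pent-3-en-2-yl]oxy}benzene, via aryloxypropanal 4 (not isolated)
Conditions: i-Bu2AlH (1.1 equiv), toluene, −78 °C; then Ph3P=CHCH3 [from EtPPh3Br, KN(SiMe3)2, THF], −78 °C → rt
Reagents that add atoms: ethyltriphenylphosphonium bromide, CC[P+](c1ccccc1)(c1ccccc1)c1ccccc1.[Br-]
Why: Low-temperature ester half-reduction followed in the same flask by a salt-free Wittig reaction of the non-stabilised ylide gives the (Z)-alkene (kinetic cis-oxaphosphetane) without handling the epimerisable α-aryloxy aldehyde, so the lactate-derived centre is untouched.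

**Step 3**
Reactants: 5 4-bromo-2-methoxy-1-{[(2R,3Z)-pent-3-en-2-yl]oxy}benzene
Product: 7 4-bromo-2-methoxy-6-[(2R,3E)-pent-3-en-2-yl]phenol, via ortho-dienone 6 (not isolated)
Conditions: PhNEt2, 190 °C, sealed tube, 12 h
Reagents that add atoms: none
Why: Aromatic Claisen [3,3]-sigmatropic rearrangement to the only free ortho position (the other is blocked by OMe, para by Br) and tautomerisation of 6; the (Z)-methyl forces the carbinol methyl pseudo-equatorial (allylic 1,3-strain), so the C–O bond is exchanged suprafacially for the C–C bond and the (R) ether centre is relayed to the (R) benzylic centre (the future C3) with an (E)-alkene.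

**Step 4**
Reactants: 7 4-bromo-2-methoxy-6-[(2R,3E)-pent-3-en-2-yl]phenol
Product: 10 (3S)-5-bromo-7-methoxy-3-methyl-2,3-dihydro-1-benzofuran-2-ol (C2 anomer mixture), via ozonide 8 (not isolated), via hydroxy-aldehyde 9 (not isolated)
Conditions: O3, CH2Cl2, −78 °C (Sudan Red 7B end point); then PPh3, −78 °C → rt
Reagents that add atoms: ozone, [O-][O+]=O
Why: Ozonolysis with reductive work-up, in which the disubstituted alkene reacts far faster than the bromoguaiacol ring and the α-aryl aldehyde 9 is trapped at once by the ortho phenol as the five-membered lactol, which shields C3 from enolisation.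

**Step 5**
Reactants: 11 4-bromo-2,6-dimethoxyphenol
Product: 12 5-bromo-1,3-dimethoxy-2-(methoxymethoxy)benzene
Conditions: NaH, MOMCl, DMF, 0 °C → rt
Reagents that add atoms: chloromethyl methyl ether (MOMCl), COCCl
Why: Williamson-type O-alkylation of the phenoxide with a reactive α-chloro ether; no stereocentre is involved.

**Step 6**
Reactants: 10 (3S)-5-bromo-7-methoxy-3-methyl-2,3-dihydro-1-benzofuran-2-ol; 12 5-bromo-1,3-dimethoxy-2-(methoxymethoxy)benzene
Product: 15 (2S)-2-(5-bromo-2-hydroxy-3-methoxyphenyl)-1-[3,5-dimethoxy-4-(methoxymethoxy)phenyl]propan-1-ol (C1 epimer mixture), via aryl Grignard reagent 13 (not isolated), via bromomagnesium phenoxide aldehyde 14 (not isolated)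
Conditions: 12 (3 equiv), Mg, THF, reflux; then 10, THF, 0 °C → rt; aq. NH4Cl
Reagents that add atoms: none
Why: Grignard addition to a lactol, in which the first equivalent of 13 deprotonates 10, the ring opens to the bromomagnesium phenoxide 14 that carries the free aldehyde, and a second equivalent arylates that aldehyde faster than it enolises; the new carbinol centre is an inconsequential epimer mixture and C3 is untouched.

**Step 7**
Reactants: 15 (2S)-2-(5-bromo-2-hydroxy-3-methoxyphenyl)-1-[3,5-dimethoxy-4-(methoxymethoxy)phenyl]propan-1-ol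
Product: 17 4-[(2S,3S)-5-bromo-7-methoxy-3-methyl-2,3-dihydro-1-benzofuran-2-yl]-2,6-dimethoxyphenol, via MOM-protected dihydrobenzofuran 16 (not isolated)
Conditions: HCl (1.25 M in MeOH), 0 °C → rt
Reagents that add atoms: none
Why: Acid-mediated dehydrative cyclisation (SN1 etherification through the para-oxygen-stabilised benzylic cation) makes both carbinol epimers converge, the ortho phenol closes the ring anti to the C3 methyl and the reversible closure settles on the more stable 2,3-trans isomer, so (3S) dictates (2S), while the same acid cleaves the MOM acetal by transacetalisation.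

**Step 8**
Reactants: 17 4-[(2S,3S)-5-bromo-7-methoxy-3-methyl-2,3-dihydro-1-benzofuran-2-yl]-2,6-dimethoxyphenol
Product: 18 odoratisol A, 4-[(2S,3S)-7-methoxy-3-methyl-5-[(1E)-prop-1-en-1-yl]-2,3-dihydro-1-benzofuran-2-yl]-2,6-dimethoxyphenol
Conditions: (E)-CH3CH=CHB(OH)2, Pd(PPh3)4 (5 mol %), K2CO3, 1,4-dioxane/H2O, 80 °C
Reagents that add atoms: (E)-prop-1-en-1-ylboronic acid, C/C=C/B(O)O
Why: Suzuki–Miyaura cross-coupling (oxidative addition of the aryl bromide to zerovalent palladium, transmetalation, reductive elimination) retains the (E)-alkene geometry, tolerates the free phenol and does not touch the two stereocentres.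

**Compound list**
1 | 4-bromo-2-methoxyphenol | COc1cc(Br)ccc1O | starting material
2 | ethyl (S)-lactate, ethyl (2S)-2-hydroxypropanoate | CCOC(=O)[C@H](C)O | starting material
3 | ethyl (2R)-2-(4-bromo-2-methoxyphenoxy)propanoate | CCOC(=O)[C@@H](C)Oc1ccc(Br)cc1OC | intermediate
4 | (2R)-2-(4-bromo-2-methoxyphenoxy)propanal | O=C[C@@H](C)Oc1ccc(Br)cc1OC | intermediate (not isolated)
5 | 4-bromo-2-methoxy-1-{[(2R,3Z)-pent-3-en-2-yl]oxy}benzene | C/C=C\[C@@H](C)Oc1ccc(Br)cc1OC | intermediate
6 | 4-bromo-2-methoxy-6-[(2R,3E)-pent-3-en-2-yl]cyclohexa-2,4-dien-1-one (ring C6 configuration not defined, lost on tautomerisation) | O=C1C(OC)=CC(Br)=CC1[C@H](C)/C=C/C | intermediate (not isolated)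
7 | 4-bromo-2-methoxy-6-[(2R,3E)-pent-3-en-2-yl]phenol | C/C=C/[C@@H](C)c1cc(Br)cc(OC)c1O | intermediate
8 | 4-bromo-2-methoxy-6-[(1S)-1-(5-methyl-1,2,4-trioxolan-3-yl)ethyl]phenol (ozonide, ring stereoisomer mixture) | CC1OOC(O1)[C@@H](C)c2cc(Br)cc(OC)c2O | intermediate (not isolated)
9 | (2S)-2-(5-bromo-2-hydroxy-3-methoxyphenyl)propanal | O=C[C@@H](C)c1cc(Br)cc(OC)c1O | intermediate (not isolated)
10 | (3S)-5-bromo-7-methoxy-3-methyl-2,3-dihydro-1-benzofuran-2-ol (C2 anomer mixture) | C[C@@H]1C(O)Oc2c(OC)cc(Br)cc21 | intermediate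
11 | 4-bromo-2,6-dimethoxyphenol | COc1cc(Br)cc(OC)c1O | starting material
12 | 5-bromo-1,3-dimethoxy-2-(methoxymethoxy)benzene | COCOc1c(OC)cc(Br)cc1OC | intermediate
13 | [3,5-dimethoxy-4-(methoxymethoxy)phenyl]magnesium bromide | COCOc1c(OC)cc([Mg]Br)cc1OC | intermediate (not isolated)
14 | bromomagnesium 4-bromo-2-methoxy-6-[(2S)-1-oxopropan-2-yl]phenolate | O=C[C@@H](C)c1cc(Br)cc(OC)c1O[Mg]Br | intermediate (not isolated)
15 | (2S)-2-(5-bromo-2-hydroxy-3-methoxyphenyl)-1-[3,5-dimethoxy-4-(methoxymethoxy)phenyl]propan-1-ol (C1 epimer mixture) | C[C@H](C(O)c1cc(OC)c(OCOC)c(OC)c1)c1cc(Br)cc(OC)c1O | intermediate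
16 | (2S,3S)-5-bromo-2-[3,5-dimethoxy-4-(methoxymethoxy)phenyl]-7-methoxy-3-methyl-2,3-dihydro-1-benzofuran | Brc1cc(OC)c2c(c1)[C@H](C)[C@@H](c1cc(OC)c(OCOC)c(OC)c1)O2 | intermediate (not isolated)
17 | 4-[(2S,3S)-5-bromo-7-methoxy-3-methyl-2,3-dihydro-1-benzofuran-2-yl]-2,6-dimethoxyphenol | Brc1cc(OC)c2c(c1)[C@H](C)[C@@H](c1cc(OC)c(O)c(OC)c1)O2 | intermediate
18 | odoratisol A, 4-[(2S,3S)-7-methoxy-3-methyl-5-[(1E)-prop-1-en-1-yl]-2,3-dihydro-1-benzofuran-2-yl]-2,6-dimethoxyphenol | C/C=C/c1cc(OC)c2c(c1)[C@H](C)[C@@H](c1cc(OC)c(O)c(OC)c1)O2 | target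

**Total step count:** 8
**Longest linear sequence:** 7 (steps 1, 2, 3, 4, 6, 7, 8 from 1 and 2; step 5 is a one-step side branch)

**Three steps most likely to fail**

Step 3. The (Z)-configured secondary ether rearranges slowly, and at 190 °C it can lose 1 by elimination or scramble 7 by the abnormal Claisen pathway. The fallback sets out from 1 and comes back at 7, and uses the other alkene geometry with the other lactate enantiomer. Mitsunobu coupling of 1 with ethyl (R)-lactate F1 gives ethyl (2S)-2-(4-bromo-2-methoxyphenoxy)propanoate F2. Reduction with i-Bu2AlH at −78 °C gives (2S)-2-(4-bromo-2-methoxyphenoxy)propanal F3. Julia–Kocienski olefination with 5-(ethylsulfonyl)-1-phenyl-1H-tetrazole and KN(SiMe3)2 gives 4-bromo-2-methoxy-1-{[(2S,3E)-pent-3-en-2-yl]oxy}benzene F4. The (E)-ether rearranges at about 170 °C through the same dienone 6. Its (S) centre with the (E)-alkene (carbinol methyl again pseudo-equatorial) delivers the same (R)-phenol 7.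

Step 6. The basic Grignard reagent may enolise the α-aryl aldehyde released from the lactol and erode C3, or the lactol may open sluggishly after deprotonation. The fallback sets out from 7 and comes back at 15, and avoids both the lactol and ozonolysis of a free phenol. Silylation of 7 (TBSCl, imidazole, DMF) gives tert-butyl{4-bromo-2-methoxy-6-[(2R,3E)-pent-3-en-2-yl]phenoxy}dimethylsilane F5. Ozonolysis (O3, then PPh3) through the ozonide tert-butyl{4-bromo-2-methoxy-6-[(1S)-1-(5-methyl-1,2,4-trioxolan-3-yl)ethyl]phenoxy}dimethylsilane F6 gives the discrete aldehyde (2S)-2-{5-bromo-2-[(tert-butyldimethylsilyl)oxy]-3-methoxyphenyl}propanal F7. Addition of 13 premixed with CeCl3 at −78 °C (a weakly basic organocerium reagent) gives (2S)-2-{5-bromo-2-[(tert-butyldimethylsilyl)oxy]-3-methoxyphenyl}-1-[3,5-dimethoxy-4-(methoxymethoxy)phenyl]propan-1-ol F8. n-Bu4NF in THF then frees the ring A phenol to give 15.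

Step 7. A single acid treatment must both close the ring and cleave the MOM acetal, and long exposure risks E1 loss to the stilbene or erosion of C3. The fallback sets out from 11 and comes back at 17, and separates ring closure from deprotection by using a fluoride-labile group. Silylation of 11 (TBSCl, imidazole, DMF) gives (4-bromo-2,6-dimethoxyphenoxy)(tert-butyl)dimethylsilane F9. Its Grignard reagent {4-[(tert-butyldimethylsilyl)oxy]-3,5-dimethoxyphenyl}magnesium bromide F10 (Mg, THF) adds to lactol 10 as in step 6, through the same bromomagnesium phenoxide 14, to give (2S)-2-(5-bromo-2-hydroxy-3-methoxyphenyl)-1-{4-[(tert-butyldimethylsilyl)oxy]-3,5-dimethoxyphenyl}propan-1-ol F11. Brief catalytic TsOH in CH2Cl2 at 0 °C closes the ring to tert-butyl{4-[(2S,3S)-5-bromo-7-methoxy-3-methyl-2,3-dihydro-1-benzofuran-2-yl]-2,6-dimethoxyphenoxy}dimethylsilane F12. n-Bu4NF in THF then gives 17 without further acid.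

**Further compounds**
F1 | step 3 | ethyl (R)-lactate | CCOC(=O)[C@@H](C)O
F2 | step 3 | ethyl (2S)-2-(4-bromo-2-methoxyphenoxy)propanoate | CCOC(=O)[C@H](C)Oc1ccc(Br)cc1OC
F3 | step 3 | (2S)-2-(4-bromo-2-methoxyphenoxy)propanal | O=C[C@H](C)Oc1ccc(Br)cc1OC
F4 | step 3 | 4-bromo-2-methoxy-1-{[(2S,3E)-pent-3-en-2-yl]oxy}benzene | C/C=C/[C@H](C)Oc1ccc(Br)cc1OC
F5 | step 6 | tert-butyl{4-bromo-2-methoxy-6-[(2R,3E)-pent-3-en-2-yl]phenoxy}dimethylsilane | C/C=C/[C@@H](C)c1cc(Br)cc(OC)c1O[Si](C)(C)C(C)(C)C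
F6 | step 6 | tert-butyl{4-bromo-2-methoxy-6-[(1S)-1-(5-methyl-1,2,4-trioxolan-3-yl)ethyl]phenoxy}dimethylsilane | CC1OOC(O1)[C@@H](C)c2cc(Br)cc(OC)c2O[Si](C)(C)C(C)(C)C
F7 | step 6 | (2S)-2-{5-bromo-2-[(tert-butyldimethylsilyl)oxy]-3-methoxyphenyl}propanal | O=C[C@@H](C)c1cc(Br)cc(OC)c1O[Si](C)(C)C(C)(C)C
F8 | step 6 | (2S)-2-{5-bromo-2-[(tert-butyldimethylsilyl)oxy]-3-methoxyphenyl}-1-[3,5-dimethoxy-4-(methoxymethoxy)phenyl]propan-1-ol | C[C@H](C(O)c1cc(OC)c(OCOC)c(OC)c1)c1cc(Br)cc(OC)c1O[Si](C)(C)C(C)(C)C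
F9 | step 7 | (4-bromo-2,6-dimethoxyphenoxy)(tert-butyl)dimethylsilane | CC(C)(C)[Si](C)(C)Oc1c(OC)cc(Br)cc1OC
F10 | step 7 | {4-[(tert-butyldimethylsilyl)oxy]-3,5-dimethoxyphenyl}magnesium bromide | CC(C)(C)[Si](C)(C)Oc1c(OC)cc([Mg]Br)cc1OC
F11 | step 7 | (2S)-2-(5-bromo-2-hydroxy-3-methoxyphenyl)-1-{4-[(tert-butyldimethylsilyl)oxy]-3,5-dimethoxyphenyl}propan-1-ol | C[C@H](C(O)c1cc(OC)c(O[Si](C)(C)C(C)(C)C)c(OC)c1)c1cc(Br)cc(OC)c1O
F12 | step 7 | tert-butyl{4-[(2S,3S)-5-bromo-7-methoxy-3-methyl-2,3-dihydro-1-benzofuran-2-yl]-2,6-dimethoxyphenoxy}dimethylsilane | Brc1cc(OC)c2c(c1)[C@H](C)[C@@H](c1cc(OC)c(O[Si](C)(C)C(C)(C)C)c(OC)c1)O2
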